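**Retrosynthetic overview**

1. Numbering: chain C1 (ring A ketone carbon), C2 (stereocentre), C3 (methine carrying the two rings B); C2 is bonded to C3' of the chromone (pyranone ring C fused to benzo ring D). The route rests on one feature: C3' and C2' are the α- and the nitrogen-bearing β-carbon of a 2-hydroxyaryl enaminone, and C2 is the β-carbon of a nitroalkene whose nitro-bearing carbon C1 is the masked ring A ketone.
2. Last disconnections: the four O-benzyl groups (hydrogenolysis) and C1=O from C1–NO2 (Nef reaction).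
3. Key disconnection: C2–C3' and O1'–C2' in one operation, from nitroalkene 13 and enaminone 3; ring C is the only ring built, all benzene rings are bought.
4. Nitroalkene 13: C1=C2 by Henry reaction and dehydration of arylnitromethane 10 (palladium-catalysed nitromethylation of bromide 9) with aldehyde 7 (epoxide homologation of benzophenone 5); enaminone 3 from ketone 2 and DMF dimethyl acetal.

Key step: step 10

Assumption: the quinine-derived squaramide is taken to deliver the enaminone to the Si face of C2 of the nitroalkene, which gives (2R); this sense follows from the bifunctional binding model only, and the quinidine-derived pseudo-enantiomer would be used in the same way if the opposite sense is found.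

**Route**

Step 1
Reactants: 1 2,4-dihydroxyacetophenone
Product: 2 1-[4-(benzyloxy)-2-hydroxyphenyl]ethan-1-one
Conditions: BnBr (1.05 equiv), K2CO3 (1.1 equiv), acetone, reflux
Reagents that add atoms: benzyl bromide, BrCc1ccccc1
Why: Williamson ether synthesis in which the 2-OH, locked in a hydrogen bond to the acetyl carbonyl, is the less reactive phenol, so one equivalent of benzyl bromide alkylates O4 selectively.

Step 2
Reactants: 2 1-[4-(benzyloxy)-2-hydroxyphenyl]ethan-1-one
Product: 3 (E)-1-[4-(benzyloxy)-2-hydroxyphenyl]-3-(dimethylamino)prop-2-en-1-one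
Conditions: DMF dimethyl acetal (1.5 equiv), PhMe, 90 °C
Reagents that add atoms: N,N-dimethylformamide dimethyl acetal, COC(OC)N(C)C
Why: Condensation of the acetyl methyl group with the amide acetal is the standard enaminone formation of 2-hydroxyacetophenones, the chelated phenol is left free and the push–pull alkene takes the (E)-geometry.

Step 3
Reactants: 4 4,4'-dihydroxybenzophenone
Product: 5 bis[4-(benzyloxy)phenyl]methanone
Conditions: BnBr (2.3 equiv), K2CO3 (3 equiv), DMF, 60 °C
Reagents that add atoms: benzyl bromide, BrCc1ccccc1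
Why: Double Williamson ether synthesis on two unhindered, acidic phenols.

Step 4
Reactants: 5 bis[4-(benzyloxy)phenyl]methanone
Product: 6 2,2-bis[4-(benzyloxy)phenyl]oxirane
Conditions: Me3S+ I− (1.5 equiv), t-BuOK (1.5 equiv), DMSO/THF, 0 °C to 20 °C; aqueous work-up, used crude
Reagents that add atoms: trimethylsulfonium iodide, C[S+](C)C.[I-]
Why: Corey–Chaykovsky epoxidation, in which the sulfonium ylide adds to the non-enolisable diaryl ketone and the betaine closes with loss of dimethyl sulfide.

Step 5
Reactants: 6 2,2-bis[4-(benzyloxy)phenyl]oxirane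
Product: 7 2,2-bis[4-(benzyloxy)phenyl]acetaldehyde
Conditions: BF3·OEt2 (5 mol %), CH2Cl2, −40 °C; NaHCO3 quench, used at once under argon
Reagents that add atoms: none
Why: Meinwald rearrangement, in which Lewis-acid opening at the doubly benzylic, alkoxy-stabilised carbon is followed by a 1,2-hydride shift from the CH2 terminus, the only group that can migrate.

Step 6
Reactants: 8 2-bromo-5-methoxyphenol
Product: 9 2-(benzyloxy)-1-bromo-4-methoxybenzene
Conditions: BnBr (1.1 equiv), K2CO3 (1.5 equiv), DMF, 20 °C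
Reagents that add atoms: benzyl bromide, BrCc1ccccc1
Why: Williamson ether synthesis on the single phenol.

Step 7
Reactants: 9 2-(benzyloxy)-1-bromo-4-methoxybenzene
Product: 10 2-(benzyloxy)-4-methoxy-1-(nitromethyl)benzene
Conditions: MeNO2 (10 equiv), Pd2(dba)3 (2.5 mol %), XPhos (6 mol %), Cs2CO3 (1.1 equiv), 3 Å MS, 1,4-dioxane, 70 °C; aq NH4Cl
Reagents that add atoms: nitromethane, C[N+](=O)[O-]
Why: Palladium-catalysed cross-coupling of an aryl bromide with the nitronate of nitromethane (nitromethylation), in which the acidic product is held as its nitronate and so is not arylated a second time.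

Step 8
Reactants: 10 2-(benzyloxy)-4-methoxy-1-(nitromethyl)benzene; 7 2,2-bis[4-(benzyloxy)phenyl]acetaldehyde
Product: 11 1-[2-(benzyloxy)-4-methoxyphenyl]-3,3-bis[4-(benzyloxy)phenyl]-1-nitropropan-2-ol (racemic diastereomer mixture)
Conditions: 1,1,3,3-tetramethylguanidine (10 mol %), THF, 0 °C, argon; AcOH quench
Reagents that add atoms: none
Why: Henry (nitroaldol) reaction in which the arylnitromethane, far more acidic than the α-C–H of the aldehyde, is the only species deprotonated by the guanidine; the two stereocentres form without control and both are removed in step 9.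

Step 9
Reactants: 11 1-[2-(benzyloxy)-4-methoxyphenyl]-3,3-bis[4-(benzyloxy)phenyl]-1-nitropropan-2-ol
Product: 13 (E)-1-[2-(benzyloxy)-4-methoxyphenyl]-3,3-bis[4-(benzyloxy)phenyl]-1-nitroprop-1-ene, via mesylate 12 (not isolated)
Conditions: MsCl (1.3 equiv), i-Pr2NEt (2.5 equiv), CH2Cl2, −40 °C to 0 °C; cold dilute HCl wash
Reagents that add atoms: none
Why: Mesylation followed by E1cB elimination through the nitronate gives the conjugated nitroalkene with the diarylmethyl group trans to the nitro group, and the low temperature and hindered amine limit migration of the double bond towards C3.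

Step 10
Reactants: 13 (E)-1-[2-(benzyloxy)-4-methoxyphenyl]-3,3-bis[4-(benzyloxy)phenyl]-1-nitroprop-1-ene; 3 (E)-1-[4-(benzyloxy)-2-hydroxyphenyl]-3-(dimethylamino)prop-2-en-1-one (1.3 equiv)
Product: 16 7-(benzyloxy)-3-{(2R)-1-[2-(benzyloxy)-4-methoxyphenyl]-3,3-bis[4-(benzyloxy)phenyl]-1-nitropropan-2-yl}-4H-chromen-4-one (C1 epimer mixture), via iminium nitronate 14 (not isolated), via aminochromanone 15 (not isolated)
Conditions: quinine-derived squaramide 3-{[3,5-bis(trifluoromethyl)phenyl]amino}-4-{[(8α,9S)-6'-methoxycinchonan-9-yl]amino}cyclobut-3-ene-1,2-dione (10 mol %), PhCl, 25 °C, slow argon purge; aq NH4Cl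
Reagents that add atoms: none
Why: Proposed new method: the two squaramide N–H bonds bind the nitro group of 13 while the quinuclidine nitrogen hydrogen-bonds the chelated phenol of 3, so the nucleophilic α-carbon of the vinylogous amide adds to C2 of the nitroalkene (C2–C3' bond) and gives iminium nitronate 14. The phenol oxygen then attacks the iminium carbon in a 6-exo-trig closure of ring C (O1'–C2' bond) to aminal 15, and E1cB loss of dimethylamine across C2'–C3' makes the chromone irreversibly while the nitronate is protonated at C1 without lasting stereochemical consequence. The closest known reaction types are the domino α-C-functionalisation and annulation of 2-hydroxyaryl enaminones with carbon electrophiles to 3-substituted chromones and the squaramide-catalysed Michael addition of enamine-type and 1,3-dicarbonyl nucleophiles to nitroalkenes. The only lasting stereocentre, C2, is set by the catalyst, which has to present the nucleophile to the Si face of C2 (C1 > C3 > H) to give (2R), the (E)-geometry of 13 fixing which face is open in the bound complex. The step needs C-alkylation in preference to O-alkylation and conjugate addition in preference to deprotonation at the doubly benzylic C3: the first is secured by the O–H···O=C hydrogen bond that holds the phenol back until the iminium ion exists, the second by the low basicity of the catalyst and by purging the dimethylamine that is set free.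

Step 11
Reactants: 16 7-(benzyloxy)-3-{(2R)-1-[2-(benzyloxy)-4-methoxyphenyl]-3,3-bis[4-(benzyloxy)phenyl]-1-nitropropan-2-yl}-4H-chromen-4-one
Product: 18 7-(benzyloxy)-3-{(2R)-1-[2-(benzyloxy)-4-methoxyphenyl]-3,3-bis[4-(benzyloxy)phenyl]-1-oxopropan-2-yl}-4H-chromen-4-one, via potassium nitronate 17 (not isolated)
Conditions: t-BuOK (1.05 equiv), THF, −78 °C; H2O (2 equiv), dimethyldioxirane (1.2 equiv, acetone), −78 °C to 0 °C; pH 7 phosphate buffer
Reagents that add atoms: dimethyldioxirane, CC1(C)OO1
Why: Oxidative Nef reaction in which the base is consumed by the acidic benzylic C1–H alone, the dioxirane oxidises the nitronate C=N bond and the adduct collapses to the ketone and nitrite, so that C2–H meets no base stronger than nitrite and keeps its configuration.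

Step 12
Reactants: 18 7-(benzyloxy)-3-{(2R)-1-[2-(benzyloxy)-4-methoxyphenyl]-3,3-bis[4-(benzyloxy)phenyl]-1-oxopropan-2-yl}-4H-chromen-4-one
Product: 19 7-hydroxy-3-[(2R)-1-(2-hydroxy-4-methoxyphenyl)-3,3-bis(4-hydroxyphenyl)-1-oxopropan-2-yl]-4H-chromen-4-one (CNP0178475.1)
Conditions: H2 (1 atm), 10% Pd/C, EtOAc/MeOH, 20 °C, stopped after uptake of four equivalents
Reagents that add atoms: none
Why: Hydrogenolysis of the four benzyl aryl ethers under neutral conditions leaves the methyl ether, the aryl ketone, the vinylogous-ester double bond of the chromone and the base-sensitive C2 stereocentre untouched.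

**Compound list**

1 | 2,4-dihydroxyacetophenone | CC(=O)c1ccc(O)cc1O | starting material
2 | 1-[4-(benzyloxy)-2-hydroxyphenyl]ethan-1-one | CC(=O)c1ccc(OCc2ccccc2)cc1O | intermediate
3 | (E)-1-[4-(benzyloxy)-2-hydroxyphenyl]-3-(dimethylamino)prop-2-en-1-one | CN(C)/C=C/C(=O)c1ccc(OCc2ccccc2)cc1O | intermediate
4 | 4,4'-dihydroxybenzophenone | O=C(c1ccc(O)cc1)c1ccc(O)cc1 | starting material
5 | bis[4-(benzyloxy)phenyl]methanone | O=C(c1ccc(OCc2ccccc2)cc1)c1ccc(OCc2ccccc2)cc1 | intermediate
6 | 2,2-bis[4-(benzyloxy)phenyl]oxirane | C1(c2ccc(OCc3ccccc3)cc2)(c2ccc(OCc3ccccc3)cc2)CO1 | intermediate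
7 | 2,2-bis[4-(benzyloxy)phenyl]acetaldehyde | O=CC(c1ccc(OCc2ccccc2)cc1)c1ccc(OCc2ccccc2)cc1 | intermediate
8 | 2-bromo-5-methoxyphenol | COc1ccc(Br)c(O)c1 | starting material
9 | 2-(benzyloxy)-1-bromo-4-methoxybenzene | COc1ccc(Br)c(OCc2ccccc2)c1 | intermediate
10 | 2-(benzyloxy)-4-methoxy-1-(nitromethyl)benzene | COc1ccc(C[N+](=O)[O-])c(OCc2ccccc2)c1 | intermediate
11 | 1-[2-(benzyloxy)-4-methoxyphenyl]-3,3-bis[4-(benzyloxy)phenyl]-1-nitropropan-2-ol, racemic diastereomer mixture | COc1ccc(C([N+](=O)[O-])C(O)C(c2ccc(OCc3ccccc3)cc2)c2ccc(OCc3ccccc3)cc2)c(OCc2ccccc2)c1 | intermediate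
12 | methanesulfonate of 11 (not isolated) | COc1ccc(C([N+](=O)[O-])C(OS(C)(=O)=O)C(c2ccc(OCc3ccccc3)cc2)c2ccc(OCc3ccccc3)cc2)c(OCc2ccccc2)c1 | intermediate
13 | (E)-1-[2-(benzyloxy)-4-methoxyphenyl]-3,3-bis[4-(benzyloxy)phenyl]-1-nitroprop-1-ene | COc1ccc(/C(=C\C(c2ccc(OCc3ccccc3)cc2)c2ccc(OCc3ccccc3)cc2)[N+](=O)[O-])c(OCc2ccccc2)c1 | intermediate
14 | zwitterionic Michael adduct: C1 nitronate, N,N-dimethyliminium at C2', C2 (R), C3' unassigned (not isolated) | COc1ccc(C(=[N+]([O-])[O-])[C@@H](C(C=[N+](C)C)C(=O)c2ccc(OCc3ccccc3)cc2O)C(c2ccc(OCc3ccccc3)cc2)c2ccc(OCc3ccccc3)cc2)c(OCc2ccccc2)c1 | intermediate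
15 | 7-(benzyloxy)-2-(dimethylamino)chroman-4-one carrying the (2R)-nitropropan-2-yl side chain at C3', C1, C2' and C3' unassigned (not isolated) | COc1ccc(C([N+](=O)[O-])[C@@H](C2C(N(C)C)Oc3cc(OCc4ccccc4)ccc3C2=O)C(c2ccc(OCc3ccccc3)cc2)c2ccc(OCc3ccccc3)cc2)c(OCc2ccccc2)c1 | intermediate
16 | 7-(benzyloxy)-3-{(2R)-1-[2-(benzyloxy)-4-methoxyphenyl]-3,3-bis[4-(benzyloxy)phenyl]-1-nitropropan-2-yl}-4H-chromen-4-one, C1 epimer mixture | COc1ccc(C([N+](=O)[O-])[C@@H](c2coc3cc(OCc4ccccc4)ccc3c2=O)C(c2ccc(OCc3ccccc3)cc2)c2ccc(OCc3ccccc3)cc2)c(OCc2ccccc2)c1 | intermediate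
17 | potassium nitronate of 16 (not isolated) | COc1ccc(C(=[N+]([O-])[O-])[C@@H](c2coc3cc(OCc4ccccc4)ccc3c2=O)C(c2ccc(OCc3ccccc3)cc2)c2ccc(OCc3ccccc3)cc2)c(OCc2ccccc2)c1.[K+] | intermediate
18 | 7-(benzyloxy)-3-{(2R)-1-[2-(benzyloxy)-4-methoxyphenyl]-3,3-bis[4-(benzyloxy)phenyl]-1-oxopropan-2-yl}-4H-chromen-4-one | COc1ccc(C(=O)[C@@H](c2coc3cc(OCc4ccccc4)ccc3c2=O)C(c2ccc(OCc3ccccc3)cc2)c2ccc(OCc3ccccc3)cc2)c(OCc2ccccc2)c1 | intermediate
19 | 7-hydroxy-3-[(2R)-1-(2-hydroxy-4-methoxyphenyl)-3,3-bis(4-hydroxyphenyl)-1-oxopropan-2-yl]-4H-chromen-4-one | COc1ccc(C(=O)[C@@H](c2coc3cc(O)ccc3c2=O)C(c2ccc(O)cc2)c2ccc(O)cc2)c(O)c1 | target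

**Totals**

Total step count: 12. Longest linear sequence: 8 steps (steps 3, 4, 5, 8, 9, 10, 11, 12, from 4,4'-dihydroxybenzophenone).

**Steps most likely to fail**

1. Step 10 (key step). The trisubstituted, β-branched nitroalkene may be too slow an acceptor, the double bond may drift under amine base out of conjugation with the nitro group into conjugation with the two rings B, the enaminone may close to the unsubstituted chromone before it is alkylated, and the facial selectivity at C2 may be poor. The fallback uses known chemistry, sets out from nitroalkene 13 and ketone 2 and comes back at 18. Ketone 2 is converted with LiN(SiMe3)2 (2.2 equiv, THF, −78 °C) into its phenoxide–enolate dianion, which adds to 13 in a lithium-enolate Michael addition and gives after acetic acid quench the racemic γ-nitro ketone 1-[4-(benzyloxy)-2-hydroxyphenyl]-4-[2-(benzyloxy)-4-methoxyphenyl]-3-{bis[4-(benzyloxy)phenyl]methyl}-4-nitrobutan-1-one F1. A reductive Nef reaction (NaOMe, MeOH, then aqueous TiCl3 buffered with NH4OAc) should give the racemic 1,4-diketone F2. DMF dimethyl acetal (PhMe, 80 °C) then condenses at the only methylene group next to a carbonyl to the enaminone F3 (not isolated), whose chelated phenol closes ring C with loss of dimethylamine to the racemic ketone F4. Preparative chromatography on a chiral stationary phase separates 18 from its (2S)-enantiomer F5, and step 12 follows.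

2. Step 9. During mesylation and elimination the amine may move the double bond of the product into the allylic nitro isomer, or the nitroaldol may revert to 10 and 7 before it is trapped. The fallback sets out from nitroaldol 11 and comes back at 16. Compound 11 is acetylated under acid catalysis (Ac2O, Sc(OTf)3 cat., MeCN, 0 °C) to the β-nitro acetate F6, which stores the nitroalkene in stable form. F6 is then placed under the conditions of step 10 with solid NaHCO3 (1.2 equiv), so that 13 is released slowly by E1cB loss of acetate and is consumed by enaminone 3 as it forms, without isolation and without exposure to an excess of amine.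

3. Step 11. Once the ketone is formed, C2–H is acidic and may epimerise if base is left over, the alkoxide or the nitronate oxygen may add to C2' of the chromone, and the dioxirane may over-oxidise the electron-rich rings. The fallback sets out from 16 and comes back at 18. Compound 16 in THF is stirred with aqueous TiCl3 buffered with NH4OAc (pH about 5 to 6, 20 °C); trivalent titanium reduces the aci-nitro form to the oxime F7 and on to the N–H imine F8, which hydrolyses in the same medium to 18 with no base stronger than acetate present.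

**Further compounds**

F1 | step 10 | 1-[4-(benzyloxy)-2-hydroxyphenyl]-4-[2-(benzyloxy)-4-methoxyphenyl]-3-{bis[4-(benzyloxy)phenyl]methyl}-4-nitrobutan-1-one, racemic diastereomer mixture | COc1ccc(C([N+](=O)[O-])C(CC(=O)c2ccc(OCc3ccccc3)cc2O)C(c2ccc(OCc3ccccc3)cc2)c2ccc(OCc3ccccc3)cc2)c(OCc2ccccc2)c1
F2 | step 10 | 1-[4-(benzyloxy)-2-hydroxyphenyl]-4-[2-(benzyloxy)-4-methoxyphenyl]-3-{bis[4-(benzyloxy)phenyl]methyl}butane-1,4-dione, racemic | COc1ccc(C(=O)C(CC(=O)c2ccc(OCc3ccccc3)cc2O)C(c2ccc(OCc3ccccc3)cc2)c2ccc(OCc3ccccc3)cc2)c(OCc2ccccc2)c1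
F3 | step 10 | 2-[(dimethylamino)methylidene] derivative of F2 (enaminone at the methylene carbon, not isolated), racemic | COc1ccc(C(=O)C(C(=CN(C)C)C(=O)c2ccc(OCc3ccccc3)cc2O)C(c2ccc(OCc3ccccc3)cc2)c2ccc(OCc3ccccc3)cc2)c(OCc2ccccc2)c1
F4 | step 10 | racemic 7-(benzyloxy)-3-{1-[2-(benzyloxy)-4-methoxyphenyl]-3,3-bis[4-(benzyloxy)phenyl]-1-oxopropan-2-yl}-4H-chromen-4-one | COc1ccc(C(=O)C(c2coc3cc(OCc4ccccc4)ccc3c2=O)C(c2ccc(OCc3ccccc3)cc2)c2ccc(OCc3ccccc3)cc2)c(OCc2ccccc2)c1
F5 | step 10 | 7-(benzyloxy)-3-{(2S)-1-[2-(benzyloxy)-4-methoxyphenyl]-3,3-bis[4-(benzyloxy)phenyl]-1-oxopropan-2-yl}-4H-chromen-4-one | COc1ccc(C(=O)[C@H](c2coc3cc(OCc4ccccc4)ccc3c2=O)C(c2ccc(OCc3ccccc3)cc2)c2ccc(OCc3ccccc3)cc2)c(OCc2ccccc2)c1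
F6 | step 9 | 1-[2-(benzyloxy)-4-methoxyphenyl]-3,3-bis[4-(benzyloxy)phenyl]-1-nitropropan-2-yl acetate, racemic diastereomer mixture | COc1ccc(C([N+](=O)[O-])C(OC(C)=O)C(c2ccc(OCc3ccccc3)cc2)c2ccc(OCc3ccccc3)cc2)c(OCc2ccccc2)c1
F7 | step 11 | 7-(benzyloxy)-3-{(2R)-1-[2-(benzyloxy)-4-methoxyphenyl]-3,3-bis[4-(benzyloxy)phenyl]-1-(hydroxyimino)propan-2-yl}-4H-chromen-4-one, oxime geometry unassigned | COc1ccc(C(=NO)[C@@H](c2coc3cc(OCc4ccccc4)ccc3c2=O)C(c2ccc(OCc3ccccc3)cc2)c2ccc(OCc3ccccc3)cc2)c(OCc2ccccc2)c1
F8 | step 11 | 7-(benzyloxy)-3-{(2R)-1-[2-(benzyloxy)-4-methoxyphenyl]-3,3-bis[4-(benzyloxy)phenyl]-1-iminopropan-2-yl}-4H-chromen-4-one | COc1ccc(C(=N)[C@@H](c2coc3cc(OCc4ccccc4)ccc3c2=O)C(c2ccc(OCc3ccccc3)cc2)c2ccc(OCc3ccccc3)cc2)c(OCc2ccccc2)c1
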